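Everything rests on cutting two bonds of the ring A benzoyl unit at once: the depside bond between the acyl carbon on C1 and O-4′ of ring B, and the ring bond C1–C6. Ring A has oxygen on C2 and C4, methyl on C3 and C6 and the carboxyl carbon on C1, which is the pattern of a folded 4-methyl-3,5,7-trioxooctanoyl chain. Heating diketo-dioxinone 4, a 2,2-dimethyl-1,3-dioxin-4-one with a 3,5-dioxohexan-2-yl group on C6, releases that chain as an acylketene. Phenol 9 adds to it, and amine-induced aldol condensation then builds and aromatises ring A. The crowded ester thus forms before its two ortho substituents exist.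

Key step: step 8

Remark on stereochemistry: the target has no stereocentre, stereogenic axis or stereogenic double bond, so it is achiral and no enantiomer has to be selected. The CH(CH3) centre of 3, 4, 10 and 11 epimerises through its enol and ends as the sp2 carbon C3 of ring A.

Remark on numbering: in 10–12 the chain is counted from the ketene/ester carbonyl (C1) through CH/CH2 (C2), C=O (C3), CH(CH3) (C4), C=O (C5), CH2 (C6) and C=O (C7) to CH3 (C8). Chain C1 becomes the depside carbonyl, chain C2–C7 become ring A C1–C6, and C8 becomes the 6-methyl group.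

Remark on protecting groups: 9 carries one free hydroxyl. The 2′-O-benzyl group keeps O-2′ out of the late methylation, and it falls together with the benzyl ester in a single hydrogenolysis.

Step 1
Reactants: 1 2,2,6-trimethyl-4H-1,3-dioxin-4-one
Product: 2 6-ethyl-2,2-dimethyl-4H-1,3-dioxin-4-one
Conditions: LDA, THF–DMPU, −78 °C; MeI, −78 → −20 °C
Reagents that add atoms: iodomethane, CI
Why: Kinetic deprotonation of the C6 methyl group gives the lithium dienolate, which in the presence of DMPU is alkylated at its γ-carbon (vinylogous enolate alkylation, known for this dioxinone).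

Step 2
Reactants: 2 6-ethyl-2,2-dimethyl-4H-1,3-dioxin-4-one
Product: 3 2,2-dimethyl-6-(3-oxobutan-2-yl)-4H-1,3-dioxin-4-one (racemic)
Conditions: LiHMDS, THF, −78 °C; AcCl (0.5 equiv per dienolate), −78 → −30 °C; cold 1 M HCl; surplus 2 recovered
Reagents that add atoms: acetyl chloride, CC(=O)Cl
Why: In this vinylogous Claisen-type C-acylation the dienolate attacks the acid chloride through its γ-carbon and the second equivalent of dienolate takes up the acidic proton of 3, which should suppress over-acylation, while the new stereocentre is formed racemic, is labile and is erased in step 8.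

Step 3
Reactants: 3 2,2-dimethyl-6-(3-oxobutan-2-yl)-4H-1,3-dioxin-4-one
Product: 4 6-(3,5-dioxohexan-2-yl)-2,2-dimethyl-4H-1,3-dioxin-4-one (racemic, labile, partly enolised)
Conditions: LDA (2.3 equiv), THF, −78 → −40 °C; MeCON(OMe)Me, −78 → −10 °C; cold 1 M HCl; used promptly
Reagents that add atoms: N-methoxy-N-methylacetamide, CON(C)C(C)=O
Why: This is a β-dicarbonyl dianion acylation (Weinreb ketone synthesis) in which the second deprotonation occurs at the terminal methyl group, that more reactive carbanion adds to the amide, and the chelated tetrahedral adduct persists until the acidic quench, so proton exchange with the product and double addition are avoided.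

Step 4
Reactants: 5 methyl 2,4-dihydroxy-3,6-dimethylbenzoate (atraric acid)
Product: 6 methyl 2-hydroxy-4-(methoxymethoxy)-3,6-dimethylbenzoate
Conditions: MOMCl (1.1 equiv), K2CO3, acetone, 0 °C → rt
Reagents that add atoms: chloromethyl methyl ether, COCCl
Why: In this chemoselective Williamson-type O-alkylation the C2 hydroxyl is hydrogen-bonded to the ester carbonyl and flanked by the C3 methyl group, so only the C4 hydroxyl should react with one equivalent of reagent.

Step 5
Reactants: 6 methyl 2-hydroxy-4-(methoxymethoxy)-3,6-dimethylbenzoate
Product: 7 2-hydroxy-4-(methoxymethoxy)-3,6-dimethylbenzoic acid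
Conditions: KOH, DMSO–H2O, 90 °C; then 1 M HCl, 0 °C, to pH 3–4
Reagents that add atoms: potassium hydroxide, [K+].[OH-] (supplies one carboxyl oxygen)
Why: Saponification (BAc2) of this di-ortho-substituted salicylate needs hot hydroxide in aqueous DMSO, the MOM acetal is inert to base, and cold, mild acidification guards against decarboxylation and acetal loss.

Step 6
Reactants: 7 2-hydroxy-4-(methoxymethoxy)-3,6-dimethylbenzoic acid
Product: 8 benzyl 2-benzyloxy-4-(methoxymethoxy)-3,6-dimethylbenzoate
Conditions: BnBr (2.5 equiv), K2CO3, DMF, rt → 60 °C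
Reagents that add atoms: benzyl bromide, BrCc1ccccc1
Why: The carboxylate is alkylated first at room temperature (SN2 at the benzylic carbon, insensitive to crowding at the carbonyl) and the chelated C2 phenoxide follows on warming (Williamson ether synthesis), so both hydrogenolysable groups are installed in one operation.

Step 7
Reactants: 8 benzyl 2-benzyloxy-4-(methoxymethoxy)-3,6-dimethylbenzoate
Product: 9 benzyl 2-benzyloxy-4-hydroxy-3,6-dimethylbenzoate
Conditions: HCl (cat.), MeOH–THF, 45 °C
Reagents that add atoms: none
Why: Acid-catalysed acetal exchange with methanol removes the MOM group and binds the formaldehyde unit as its dimethyl acetal, while the benzyl ether and the hindered benzyl ester are inert.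

Step 8
Reactants: 4 6-(3,5-dioxohexan-2-yl)-2,2-dimethyl-4H-1,3-dioxin-4-one; 9 benzyl 2-benzyloxy-4-hydroxy-3,6-dimethylbenzoate
Product: 13 benzyl 2-benzyloxy-4-(2,4-dihydroxy-3,6-dimethylbenzoyloxy)-3,6-dimethylbenzoate, via acylketene 10 (not isolated), via aryl triketo ester 11 (not isolated), via aldol carbinol 12 (not isolated)
Conditions: 9 in PhMe (concentrated), 110 °C, slow addition of 4 (1.2 equiv), N2 sweep; then Et3N, CH2Cl2, rt; then TFA, rt
Reagents that add atoms: none
Why: At 110 °C 4 undergoes a retro-hetero-Diels–Alder fragmentation, acetone leaves with the nitrogen stream, and the sp carbon of acylketene 10 is attacked by the only free hydroxyl of 9 (C4′–OH), the known trapping of dioxinone-derived acylketenes by alcohols and phenols, so that the acyl C–O bond of 11 forms without a coupling reagent. Triethylamine then removes a proton from chain C2, the methylene between the aryl ester and the C3 ketone, this carbon adds to the C7 methyl ketone to give 12, and loss of water (completed by TFA) with enolisation of C3 and C5 delivers the resorcylate ring, which is the established diketo-dioxinone to resorcylate ester sequence. Ring A closes by a 6-exo-trig aldol addition that reads as 6-(enolendo) when the enolate is drawn towards the C3 ketone and as 6-(enolexo) when it is drawn towards the ester carbonyl, both of them favoured modes. No stereocentre remains, because the labile C4 centre and the centres of 12 all become sp2 ring atoms. Two selectivities are needed: intermolecular O–H capture has to outrun attack of the C5 enol oxygen on the ketene, and C2-to-C7 closure has to outrun the two paths that expel the phenol, namely C5–O-to-C1 lactonisation (4-hydroxy-2-pyranone) and C6-to-C1 Claisen closure (acylphloroglucinol). They are secured by the slow addition of 4 to a concentrated solution of 9, by C2 being the most acidic carbon of 11, by the unhindered methyl ketone at C7, by the C4 methyl group, which lowers the enol content of the C3/C5 diketone, and by a weak amine base in an aprotic medium, while aromatisation makes the aldol path irreversible.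

Step 9
Reactants: 13 benzyl 2-benzyloxy-4-(2,4-dihydroxy-3,6-dimethylbenzoyloxy)-3,6-dimethylbenzoate
Product: 14 benzyl 2-benzyloxy-4-(2,4-dimethoxy-3,6-dimethylbenzoyloxy)-3,6-dimethylbenzoate
Conditions: MeI (excess), K2CO3 (anhydrous), DMF, rt → 40 °C
Reagents that add atoms: iodomethane, CI
Why: In this double Williamson methylation the two ring A hydroxyls are the only acidic sites, the free C4–OH reacts first and the chelated C2–OH on gentle warming, and the di-ortho-substituted depside carbonyl meets no external nucleophile under anhydrous carbonate.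

Step 10
Reactants: 14 benzyl 2-benzyloxy-4-(2,4-dimethoxy-3,6-dimethylbenzoyloxy)-3,6-dimethylbenzoate
Product: 15 diffractaic acid, 4-(2,4-dimethoxy-3,6-dimethylbenzoyloxy)-2-hydroxy-3,6-dimethylbenzoic acid
Conditions: H2 (1 atm), 10% Pd/C, EtOAc, rt
Reagents that add atoms: none
Why: Catalytic hydrogenolysis cleaves the two benzylic C–O bonds (ester and ether) under neutral conditions that leave the aryl ester, the methyl ethers and the arenes untouched.

Compound list
1 | 2,2,6-trimethyl-4H-1,3-dioxin-4-one | CC1=CC(=O)OC(C)(C)O1 | starting material
2 | 6-ethyl-2,2-dimethyl-4H-1,3-dioxin-4-one | CCC1=CC(=O)OC(C)(C)O1 | intermediate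
3 | 2,2-dimethyl-6-(3-oxobutan-2-yl)-4H-1,3-dioxin-4-one (racemic, labile) | CC(=O)C(C)C1=CC(=O)OC(C)(C)O1 | intermediate
4 | 6-(3,5-dioxohexan-2-yl)-2,2-dimethyl-4H-1,3-dioxin-4-one (racemic, labile) | CC(=O)CC(=O)C(C)C1=CC(=O)OC(C)(C)O1 | intermediate
5 | methyl 2,4-dihydroxy-3,6-dimethylbenzoate (atraric acid) | COC(=O)c1c(C)cc(O)c(C)c1O | starting material
6 | methyl 2-hydroxy-4-(methoxymethoxy)-3,6-dimethylbenzoate | COCOc1cc(C)c(C(=O)OC)c(O)c1C | intermediate
7 | 2-hydroxy-4-(methoxymethoxy)-3,6-dimethylbenzoic acid | COCOc1cc(C)c(C(=O)O)c(O)c1C | intermediate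
8 | benzyl 2-benzyloxy-4-(methoxymethoxy)-3,6-dimethylbenzoate | COCOc1cc(C)c(C(=O)OCc2ccccc2)c(OCc2ccccc2)c1C | intermediate
9 | benzyl 2-benzyloxy-4-hydroxy-3,6-dimethylbenzoate | Cc1cc(O)c(C)c(OCc2ccccc2)c1C(=O)OCc1ccccc1 | intermediate
10 | acylketene, 4-methyl-3,5,7-trioxooct-1-en-1-one (not isolated, racemic) | CC(=O)CC(=O)C(C)C(=O)C=C=O | intermediate
11 | aryl triketo ester, benzyl 2-benzyloxy-3,6-dimethyl-4-(4-methyl-3,5,7-trioxooctanoyloxy)benzoate (not isolated, racemic) | CC(=O)CC(=O)C(C)C(=O)CC(=O)Oc1cc(C)c(C(=O)OCc2ccccc2)c(OCc2ccccc2)c1C | intermediate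
12 | aldol carbinol, benzyl 2-benzyloxy-4-[(2-hydroxy-2,5-dimethyl-4,6-dioxocyclohexane-1-carbonyl)oxy]-3,6-dimethylbenzoate (not isolated, mixture of stereoisomers and tautomers) | CC1(O)CC(=O)C(C)C(=O)C1C(=O)Oc1cc(C)c(C(=O)OCc2ccccc2)c(OCc2ccccc2)c1C | intermediate
13 | benzyl 2-benzyloxy-4-(2,4-dihydroxy-3,6-dimethylbenzoyloxy)-3,6-dimethylbenzoate | Cc1cc(O)c(C)c(O)c1C(=O)Oc1cc(C)c(C(=O)OCc2ccccc2)c(OCc2ccccc2)c1C | intermediate
14 | benzyl 2-benzyloxy-4-(2,4-dimethoxy-3,6-dimethylbenzoyloxy)-3,6-dimethylbenzoate | COc1cc(C)c(C(=O)Oc2cc(C)c(C(=O)OCc3ccccc3)c(OCc3ccccc3)c2C)c(OC)c1C | intermediate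
15 | diffractaic acid (achiral) | COc1cc(C)c(C(=O)Oc2cc(C)c(C(=O)O)c(O)c2C)c(OC)c1C | target

Total step count: 10.
Longest linear sequence: 7 steps (5 → 6 → 7 → 8 → 9 → 13 → 14 → 15). The dioxinone branch (1 → 4) contributes 3 steps and joins in step 8.

Steps most likely to fail

Step 8. Capture of the ketene by a hindered, electron-poor phenol may be too slow, so the ketene would be consumed by internal O-cyclisation. Alternatively, the aryl ester may be lost again through lactonisation or Claisen closure during the base treatment. The fallback gives up building ring A on the ester and acylates 9 with a preformed ring A acid.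
- It sets out from 5, which is exhaustively O-methylated (MeI, K2CO3, DMF, 60 °C) to methyl 2,4-dimethoxy-3,6-dimethylbenzoate F1.
- F1 is saponified (KOH, aqueous DMSO, 90 °C) to 2,4-dimethoxy-3,6-dimethylbenzoic acid F2.
- F2 is activated with trifluoroacetic anhydride in toluene as 2,4-dimethoxy-3,6-dimethylbenzoic trifluoroacetic anhydride F3, which acylates the C4′ hydroxyl of 9 at room temperature.
- The fallback comes back to the route at 14 and so also bypasses step 9.

Step 3. Three processes are the dangers: incomplete dianion formation, proton transfer from the enolisable amide to the dianion, and premature cyclisation of the tricarbonyl chain during work-up or on silica. The fallback replaces acylation by addition and oxidation.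
- It sets out from 3, whose dianion (LDA, THF, −78 °C) adds to acetaldehyde in a fast aldol reaction whose product is no more acidic than the substrate. This gives 6-(5-hydroxy-3-oxohexan-2-yl)-2,2-dimethyl-4H-1,3-dioxin-4-one F4.
- Dess–Martin oxidation of F4 under neutral conditions (CH2Cl2, rt) comes back to the route at 4.

Step 2. Because the nucleophilic γ-carbon of the dienolate of 2 is secondary, O-acylation or reaction through the α-carbon may compete with the desired C–C bond formation. The fallback inverts the order of the two bond formations.
- It sets out from 1, whose unhindered primary dienolate (LiHMDS, THF, −78 °C) is acylated with acetyl chloride to 2,2-dimethyl-6-(2-oxopropyl)-4H-1,3-dioxin-4-one F5.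
- The stabilised enolate of F5 is then mono-C-methylated at the doubly activated methylene (K2CO3, MeI 1.0 equiv, acetone, rt).
- The fallback comes back to the route at 3 and bypasses steps 1 and 2.

Further compounds
F1 | step 8 | methyl 2,4-dimethoxy-3,6-dimethylbenzoate | COC(=O)c1c(C)cc(OC)c(C)c1OC
F2 | step 8 | 2,4-dimethoxy-3,6-dimethylbenzoic acid | COc1cc(C)c(C(=O)O)c(OC)c1C
F3 | step 8 | 2,4-dimethoxy-3,6-dimethylbenzoic trifluoroacetic anhydride | COc1cc(C)c(C(=O)OC(=O)C(F)(F)F)c(OC)c1C
F4 | step 3 | 6-(5-hydroxy-3-oxohexan-2-yl)-2,2-dimethyl-4H-1,3-dioxin-4-one (mixture of diastereomers) | CC(O)CC(=O)C(C)C1=CC(=O)OC(C)(C)O1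
F5 | step 2 | 2,2-dimethyl-6-(2-oxopropyl)-4H-1,3-dioxin-4-one | CC(=O)CC1=CC(=O)OC(C)(C)O1
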